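The earlier runs and the new flask come from a simulation on assumed constants; the scatter is artificial.

My unit is the charge of starting material, and every amount below is a fraction of it, partner included. Maple thus holds 1.50 equivalents of partner and elm 0.370, and in maple the starting material is the limiting reagent.

| flask | starting material | partner | protic impurity | temperature | remark | time |
|---|---|---|---|---|---|---|
| north | 27 mM (in portions, 4) | 14 mM | 27 mM | 10 °C | run made earlier; portions every 1.0 h |  |
| west | 27 mM (in portions, 4) | 53 mM | 27 mM | 25 °C | run made earlier; portions every 1.0 h |  |
| elm | 27 mM | 10.0 mM | 27.0 mM | 25 °C | everything together at the start | 10 h |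
| maple | 27 mM (in portions, 4) | 40.5 mM | 27.0 mM | 25 °C | the portions of starting material follow each other after 1.0 h, the first at the start | 10 h |

| run | time / h | product / % | starting material / % |
|---|---|---|---|
| north | 5.00 | 0.2 | 58.7 |
| north | 10.0 | 1.1 | 33.0 |
| north | 15.0 | 2.4 | 20.8 |
| north | 20.0 | 3.1 | 15.7 |
| west | 2.50 | 3.0 | 35.1 |
| west | 5.00 | 10.2 | 18.7 |
| west | 8.00 | 20.9 | 5.6 |
| west | 10.0 | 25.6 | 1.9 |

(scatter of a reading: 1 percentage point)

- which one finishes higher in amount of product, in percent of the starting material charged ("neither" within 2 percentage points) (elm / maple / neither)
- amount of product at the end, in percent of the starting material charged, elm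
- amount of product at the end, in percent of the starting material charged, maple

- the numbers in the tables scatter by 1 percentage point (one standard deviation)

I keep the books on west, which shares maple's temperature, portions and impurity. At 10.0 h, 1.9% is still starting material, 25.6% is product, and 72.5% stands in no reading. North, colder and with less partner, shows the same kind of gap, with 3.1% product and 15.7% starting material at 20.0 h. The unread entry need not be lost. From 8.00 h to 10.0 h in west, product gains 4.7 percentage points while starting material drops by 3.7 points, a difference within the scatter, so I read it as a hint of a store that partner draws on.

I therefore let the product entry follow partner, holding impurity, portions, temperature and time as in west. The product fraction per equivalent of partner, which I call the partner yield 13.0%, is my one carried figure. For maple it books 19.6% as product. With west's 1.9% left over, 78.5% goes to the unread entry, and the books close. For elm it gives 4.83%, a rougher figure: elm takes its charge in one go, and west did not. So I expect maple to finish higher than elm, by 15 points.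

The forecast names maple, with 10% for elm, above my figure, and 21% for maple, and calls itself “a rough, model-dependent estimate”.

The flask gives maple, with elm at 7.85% and maple at 20.5%.

    starting material → intermediate (k = 0.00360 min⁻¹, Ea = 100 kJ mol⁻¹)
    partner + intermediate → product (k = 0.0507 M⁻¹ min⁻¹, Ea = 54.0 kJ mol⁻¹)
    starting material + protic impurity → quenched substrate (k = 0.281 M⁻¹ min⁻¹, Ea = 47.0 kJ mol⁻¹)
    (constants at 25 °C)

The partner yield lands near maple, 19.6% against 20.5%, while elm finishes above it, at 7.85% against 4.83%. Two things acting together hold maple's product down, each only a part of the story: the passing of starting material and protic impurity into quenched substrate, and the time given. Without that passing, maple stands at 35.5% instead of 20.5%, and left ten times as long it stands at 41.6%, for at 10.0 h maple still holds 19.9% as intermediate.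

For a neighbour of maple with 0.889 equiv of partner, the partner yield gives 11.6%. That flask gives 13.9%, with 26.4% still standing as intermediate.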